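## Analysis of the target

Artopetelin C (22) is a 2-arylbenzofuran. Ring A (C3a, C4–C7, C7a) is a phloroglucinol ring whose three oxygens are O1 of the furan (ring B: O1, C2, C3, C3a, C7a), the C4 hydroxyl and the C6 hydroxyl; C7, between O1 and the C6 hydroxyl, carries a 1,1-dimethylallyl group. Ring C (C1'–C6') is a pentasubstituted resorcinol: C1' is bonded to C2, C2' bears a prenyl group, C3' a free hydroxyl, C4' a hydrogen, and C5'–O and C6'–CH2 are joined in a 2,2-dimethyldihydropyran, so ring C is a chroman. The molecule has no stereocentre and is achiral; the only stereochemical element on the way is an alkene geometry that is lost again. Sensitive features are three isolated alkenes, two of them next to a free phenol (C3'–OH with the C2' prenyl, C6–OH with the C7 dimethylallyl), so acid or electrophilic metals would close further rings, and electron-rich phenols that oxidise easily; hydrogenation and strong acid are excluded once the prenyl groups are present. The difficulties are regiochemical: the three oxygens of ring A must take three different roles, C7 must be told from C5, ring C has five different substituents, and the C2–C1' bond ends at a carbon flanked by two ortho alkyl groups. The strategy rests on one feature: O1 and the C4 oxygen are the two ortho oxygens of a phloroglucinol ring whose third oxygen (C6–O) can carry a prenyl ether. A stilbene with a 2,6-dihydroxy-4-prenyloxyphenyl ring therefore closes O1–C2 with either hydroxyl to the same product, and the C6 ether that remains is the precursor of the C7 side chain.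

## Retrosynthetic reasoning

22 ⇒ 21. The last operation is only the removal of two aryl silyl ethers (C4–O and C3'–O). Silyl ethers are chosen because fluoride cleaves them without acid, base or hydrogen, none of which the two phenol/alkene pairs of 22 would tolerate.

21 ⇒ 20. The bond from C7 to the quaternary carbon of the 1,1-dimethylallyl group is cut. A quaternary benzylic carbon with a vinyl group ortho to a phenol is the signature of an aromatic Claisen rearrangement of a prenyl ether, so the side chain is traced back to the C6 prenyl ether of 20. The forward reaction must choose C7 over C5; the bulky silyl ether on the C4 oxygen of 20 shields C5, and the para position (C3a) is a ring-fusion carbon, so the group cannot travel further.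

20 ⇒ 19. Silylation of the single free hydroxyl of 19. This is the point where the C4 and C6 oxygens, already different (hydroxyl and prenyl ether), receive their final roles.

19 ⇒ 18. The O1–C2 bond is cut, which opens ring B to the E-stilbene 18. It is cut here and not at C2–C1' because the hindered aryl–heteroaryl bond then never has to be made by coupling: C2 and C3 come from the stilbene alkene. The two hydroxyls of ring A in 18 are equivalent, so the forward oxidative cyclisation has no regiochemical choice. It must only react at the stilbene alkene and not at the prenyl alkenes, which is why the ring C phenol stays silylated.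

18 ⇒ 17 ⇒ 12 + 16. The two ring A phenols are protected for the olefination as tert-butyldimethylsilyl ethers, which can be removed while the triisopropylsilyl ether on ring C stays. The stilbene C=C of 17 is cut to the ring C benzylic phosphonate 12 and the ring A aldehyde 16. The aldehyde is placed on ring A because the formyl carbon of commercial 13 already marks the one carbon of the phloroglucinol that must carry the alkene.

16 ⇒ 15 ⇒ 13 + 14. Silylation, and before it O-alkylation of 13 with prenyl bromide 14 at the hydroxyl para to the formyl group. The symmetry of 13 means only this one oxygen has to be distinguished.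

12 ⇒ 11 ⇒ 10 ⇒ 9 ⇒ 8. Functional-group changes at the C5 carbon of the chroman: phosphonate from bromide, bromide from alcohol, alcohol from the methyl ester, after silylation of the phenol of 8. The ester is kept up to 8 because it is the group that directs both ring-forming sigmatropic steps.

8 ⇒ 7 ⇒ 6 ⇒ 5. The C6–prenyl bond is cut. An unbranched prenyl group ortho to a phenol comes from the Claisen rearrangement of a 1,1-dimethylallyl ether (7), made by semihydrogenation of the propargyl ether 6, itself from phenol 5 and chloride 2. The forward shift must go to C6 and not C8; C6 is ortho to the ester and para to the ring oxygen, and both effects favour it.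

5 ⇒ 4 ⇒ 3 ⇒ 1 + 2. The pyran ring is cut at C4–C4a and traced to the mono-propargyl ether 3 of methyl 3,5-dihydroxybenzoate 1. The thermal rearrangement of 3 gives chromene 4, and hydrogenation of 4 gives chroman 5 while no other alkene is present. The same directing argument (ortho to the ester, para to the free hydroxyl) applies, and the same reagent 2 serves for both carbon substituents of ring C.

## Alternatives that were turned down

Alternative 1: Ring C is cut at C1'–C2' and C5'–C6' and assembled by a Diels–Alder reaction between the benzofuran-2-yl alkynone A2 and the prenylated 1-methoxy-1,3-bis(trimethylsilyloxy)diene A3. Loss of the methoxy group aromatises the adduct to the acylresorcinol A1.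
- For: the five substituents of ring C are placed by the polarity of the two partners with no directing-group argument, and the crowded C2–C1' environment is built by cycloaddition, not coupling. On regiocontrol of ring C this is stronger than the chosen route, which relies on substituent effects in two sigmatropic shifts.
- Against: A2 already contains the complete benzofuran with its C7 dimethylallyl group and a C2 alkynyl ketone, so all of ring A and ring B chemistry must precede it. A1 is not at the right oxidation level: the enone must close to a chromanone, and the chromanone carbonyl must then be removed in the presence of three alkenes and two phenol/alkene pairs. The diene terminus that must bond to the aryl-bearing alkyne carbon is substituted, so a stepwise Michael pathway with loss of regiocontrol is possible.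
- In comparison, the chosen route delivers ring C as a chroman from the start and finishes with three mild steps.

Alternative 2: The C2–C1' bond and the C2'–CH2 bond are made in one flask. The benzofuran A5 is magnesiated at C2 and adds to the chroman 5,6-aryne released from the iodo sulfonate A6; the resulting C2' arylmagnesium is prenylated under copper catalysis to the tris(silyl ether) A4.
- For: it is the most convergent plan, only desilylation follows, and the silyloxy group next to the aryne directs the nucleophile to C1'. On convergence and on the length of the end game it is stronger than the chosen route.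
- Against: both halves must be complete beforehand. A5 still needs the C7 side chain. A6 is a hexasubstituted benzene carrying an iodine and a sulfonate that are absent from the target, and one of them sits on the carbon meta to both oxygens, which is hard to functionalise. The aryne is flanked on both sides, the nucleophile is hindered, and allylic substitution by a crowded arylmagnesium can give the branched isomer.
- In comparison, the chosen route builds ring B from a commercial, symmetric aldehyde and needs no throw-away substituents.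

Alternative 3: Ring A is cut at C3a–C4, C4–C5 and C6–C7. Photochemical Wolff rearrangement of the furyl diazo ketone A8 gives a ketene that adds the siloxyacetylene A9; the cyclobutenone opens and closes onto furan C3 to give the phenol A7.
- For: ring A arrives with the C4 hydroxyl free and the C6 oxygen silylated, so the two oxygens are differentiated by construction, and the dimethylallyl group is in place without a Claisen step. On both points it is stronger than the chosen route, which needs a silylation and a regioselective rearrangement.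
- Against: A8 requires a bond between a furan and the di-ortho-substituted ring C, and a diazo group on a carbon next to a quaternary allylic centre. The ketene has a quaternary substituent, which slows the cycloaddition. The closure must dearomatise the furan. The photolysis is run in the presence of aryl and alkene chromophores.
- In comparison, the chosen route uses only reaction types with close precedent and takes ring A from a commercial phloroglucinol aldehyde.

Key step: step 15

Remark: the target is achiral; the only stereochemical element in the route is the E geometry of 17 and 18, which the key step erases.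

## Route

Step 1
Reactants: 1 methyl 3,5-dihydroxybenzoate; 2 3-chloro-3-methylbut-1-yne
Product: 3 methyl 3-hydroxy-5-[(2-methylbut-3-yn-2-yl)oxy]benzoate
Conditions: 1 (3 equiv), DBU, CuCl2·2H2O (cat.), MeCN, 0 °C
Reagents that add atoms: none
Why: Copper-catalysed O-propargylation of a phenol with a tertiary propargylic chloride is a standard route to aryl 1,1-dimethylpropargyl ethers; the symmetric diol 1 is used in excess so that the reaction stops at the mono-ether, and unreacted 1 is recovered.

Step 2
Reactants: 3 methyl 3-hydroxy-5-[(2-methylbut-3-yn-2-yl)oxy]benzoate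
Product: 4 methyl 7-hydroxy-2,2-dimethyl-2H-chromene-5-carboxylate
Conditions: PhNEt2, 190 °C
Reagents that add atoms: none
Why: Thermal aryl propargyl ether rearrangement: a [3,3] shift to the ortho carbon, enolisation, 1,5-hydrogen shift and oxa-6π electrocyclisation give the 2,2-dimethylchromene. The shift should go to the carbon between the ether and the ester, which is ortho to the electron-withdrawing ester and para to the free hydroxyl, and not to the carbon between the two oxygens.

Step 3
Reactants: 4 methyl 7-hydroxy-2,2-dimethyl-2H-chromene-5-carboxylate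
Product: 5 methyl 7-hydroxy-2,2-dimethyl-3,4-dihydro-2H-chromene-5-carboxylate
Conditions: H2 (1 atm), Pd/C, EtOAc, rt
Reagents that add atoms: none
Why: Catalytic hydrogenation of the styrene-type C3=C4 bond; ester and phenol are inert, and the pyran ring is saturated here because no prenyl group is present yet.

Step 4
Reactants: 5 methyl 7-hydroxy-2,2-dimethyl-3,4-dihydro-2H-chromene-5-carboxylate; 2 3-chloro-3-methylbut-1-yne
Product: 6 methyl 2,2-dimethyl-7-[(2-methylbut-3-yn-2-yl)oxy]-3,4-dihydro-2H-chromene-5-carboxylate
Conditions: DBU, CuCl2·2H2O (cat.), MeCN, 0 °C → rt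
Reagents that add atoms: none
Why: The same copper-catalysed phenol propargylation as in step 1, now on the single hydroxyl of 5.

Step 5
Reactants: 6 methyl 2,2-dimethyl-7-[(2-methylbut-3-yn-2-yl)oxy]-3,4-dihydro-2H-chromene-5-carboxylate
Product: 7 methyl 2,2-dimethyl-7-[(2-methylbut-3-en-2-yl)oxy]-3,4-dihydro-2H-chromene-5-carboxylate
Conditions: H2 (1 atm), Pd/CaCO3 poisoned with Pb(OAc)2 (Lindlar catalyst), quinoline, EtOAc, rt
Reagents that add atoms: none
Why: Semihydrogenation of the terminal alkyne over the poisoned palladium catalyst stops at the 1,1-dimethylallyl ether, the ether type that transfers an unbranched prenyl group in an aromatic Claisen rearrangement.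

Step 6
Reactants: 7 methyl 2,2-dimethyl-7-[(2-methylbut-3-en-2-yl)oxy]-3,4-dihydro-2H-chromene-5-carboxylate
Product: 8 methyl 7-hydroxy-2,2-dimethyl-6-(3-methylbut-2-en-1-yl)-3,4-dihydro-2H-chromene-5-carboxylate
Conditions: xylenes, 130 °C
Reagents that add atoms: none
Why: Aromatic Claisen rearrangement of an aryl 1,1-dimethylallyl ether: the [3,3] shift delivers the unbranched prenyl group to an ortho carbon and tautomerisation restores the phenol. C6 is ortho to the ester and para to the ring oxygen, two effects that favour it over C8, which lies between two oxygens.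

Step 7
Reactants: 8 methyl 7-hydroxy-2,2-dimethyl-6-(3-methylbut-2-en-1-yl)-3,4-dihydro-2H-chromene-5-carboxylate
Product: 9 methyl 2,2-dimethyl-6-(3-methylbut-2-en-1-yl)-7-[(triisopropylsilyl)oxy]-3,4-dihydro-2H-chromene-5-carboxylate
Conditions: TIPSCl, imidazole, DMAP (cat.), DMF, 40 °C
Reagents that add atoms: chlorotriisopropylsilane, CC(C)[Si](Cl)(C(C)C)C(C)C
Why: Standard silylation of a phenol. The triisopropylsilyl ether is chosen because it must outlast hydride, heat, base and the later removal of the tert-butyldimethylsilyl ethers, and because it stops the ortho-prenylphenol from adding to its own alkene in the key step.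

Step 8
Reactants: 9 methyl 2,2-dimethyl-6-(3-methylbut-2-en-1-yl)-7-[(triisopropylsilyl)oxy]-3,4-dihydro-2H-chromene-5-carboxylate
Product: 10 {2,2-dimethyl-6-(3-methylbut-2-en-1-yl)-7-[(triisopropylsilyl)oxy]-3,4-dihydro-2H-chromen-5-yl}methanol
Conditions: i-Bu2AlH, CH2Cl2, −78 → 0 °C; aq. potassium sodium tartrate
Reagents that add atoms: none
Why: Hydride reduction of the di-ortho-substituted benzoate to the benzylic alcohol; the aryl silyl ether and the trisubstituted alkene are inert to i-Bu2AlH at low temperature.

Step 9
Reactants: 10 {2,2-dimethyl-6-(3-methylbut-2-en-1-yl)-7-[(triisopropylsilyl)oxy]-3,4-dihydro-2H-chromen-5-yl}methanol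
Product: 11 {[5-(bromomethyl)-2,2-dimethyl-6-(3-methylbut-2-en-1-yl)-3,4-dihydro-2H-chromen-7-yl]oxy}triisopropylsilane
Conditions: CBr4, PPh3, CH2Cl2, 0 °C
Reagents that add atoms: carbon tetrabromide, BrC(Br)(Br)Br
Why: Appel bromination converts the benzylic alcohol into the bromide under neutral conditions that spare the prenyl alkene and the silyl ether.

Step 10
Reactants: 11 {[5-(bromomethyl)-2,2-dimethyl-6-(3-methylbut-2-en-1-yl)-3,4-dihydro-2H-chromen-7-yl]oxy}triisopropylsilane
Product: 12 diethyl ({2,2-dimethyl-6-(3-methylbut-2-en-1-yl)-7-[(triisopropylsilyl)oxy]-3,4-dihydro-2H-chromen-5-yl}methyl)phosphonate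
Conditions: P(OEt)3 (neat), 130 °C
Reagents that add atoms: triethyl phosphite, CCOP(OCC)OCC
Why: Michaelis–Arbuzov reaction of a benzylic bromide with triethyl phosphite; the volatile bromoethane leaves the hot mixture.

Step 11
Reactants: 13 2,4,6-trihydroxybenzaldehyde; 14 prenyl bromide (1-bromo-3-methylbut-2-ene)
Product: 15 2,6-dihydroxy-4-[(3-methylbut-2-en-1-yl)oxy]benzaldehyde
Conditions: K2CO3 (1 equiv), acetone, 0 °C → rt
Reagents that add atoms: none
Why: Williamson etherification with one equivalent of weak base: the C4 hydroxyl, para to the formyl group, is the most acidic and is not hydrogen-bonded to the carbonyl, so it should be alkylated first. Because 13 and 15 are symmetric, only this one oxygen has to be distinguished.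

Step 12
Reactants: 15 2,6-dihydroxy-4-[(3-methylbut-2-en-1-yl)oxy]benzaldehyde
Product: 16 2,6-bis[(tert-butyldimethylsilyl)oxy]-4-[(3-methylbut-2-en-1-yl)oxy]benzaldehyde
Conditions: TBSCl (excess), imidazole, DMF, rt
Reagents that add atoms: tert-butylchlorodimethylsilane, CC(C)(C)[Si](C)(C)Cl
Why: Silylation of both ortho phenols gives a base-stable aldehyde for the olefination; excess reagent is used because one hydroxyl is hydrogen-bonded to the carbonyl.

Step 13
Reactants: 12 diethyl ({2,2-dimethyl-6-(3-methylbut-2-en-1-yl)-7-[(triisopropylsilyl)oxy]-3,4-dihydro-2H-chromen-5-yl}methyl)phosphonate; 16 2,6-bis[(tert-butyldimethylsilyl)oxy]-4-[(3-methylbut-2-en-1-yl)oxy]benzaldehyde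
Product: 17 (E)-1-{2,6-bis[(tert-butyldimethylsilyl)oxy]-4-[(3-methylbut-2-en-1-yl)oxy]phenyl}-2-{2,2-dimethyl-6-(3-methylbut-2-en-1-yl)-7-[(triisopropylsilyl)oxy]-3,4-dihydro-2H-chromen-5-yl}ethene
Conditions: KN(SiMe3)2, THF, −78 °C; then 16, −78 °C → rt
Reagents that add atoms: none
Why: Horner–Wadsworth–Emmons olefination of a benzylic phosphonate anion with an aromatic aldehyde, which should give the E-stilbene by elimination from the less crowded oxyanion. The formyl carbon of 16 fixes which ring A carbon carries the alkene, and the non-nucleophilic amide base leaves the aryl silyl ethers alone.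

Step 14
Reactants: 17 (E)-1-{2,6-bis[(tert-butyldimethylsilyl)oxy]-4-[(3-methylbut-2-en-1-yl)oxy]phenyl}-2-{2,2-dimethyl-6-(3-methylbut-2-en-1-yl)-7-[(triisopropylsilyl)oxy]-3,4-dihydro-2H-chromen-5-yl}ethene
Product: 18 (E)-2-(2-{2,2-dimethyl-6-(3-methylbut-2-en-1-yl)-7-[(triisopropylsilyl)oxy]-3,4-dihydro-2H-chromen-5-yl}ethenyl)-5-[(3-methylbut-2-en-1-yl)oxy]benzene-1,3-diol
Conditions: K2CO3 (0.5 equiv), MeOH–THF, 0 °C → rt, Ar
Reagents that add atoms: none
Why: Base-mediated methanolysis of phenolic silyl ethers: the two tert-butyldimethylsilyl ethers on the somewhat more acidic ring A phenols should be cleaved, while the triisopropylsilyl ether on ring C, more hindered at silicon and flanked by the prenyl group, is expected to persist at low temperature.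

Step 15
Reactants: 18 (E)-2-(2-{2,2-dimethyl-6-(3-methylbut-2-en-1-yl)-7-[(triisopropylsilyl)oxy]-3,4-dihydro-2H-chromen-5-yl}ethenyl)-5-[(3-methylbut-2-en-1-yl)oxy]benzene-1,3-diol
Product: 19 2-{2,2-dimethyl-6-(3-methylbut-2-en-1-yl)-7-[(triisopropylsilyl)oxy]-3,4-dihydro-2H-chromen-5-yl}-6-[(3-methylbut-2-en-1-yl)oxy]-1-benzofuran-4-ol
Conditions: PdCl2(MeCN)2 (10 mol%), NaOAc, O2 (1 atm), DMSO, 60 °C
Reagents that add atoms: none
Why: This is a Wacker-type intramolecular oxidative alkoxylation, the known palladium-catalysed conversion of 2-hydroxystilbenes into 2-arylbenzofurans. Divalent palladium binds the stilbene double bond of 18, and one of the two equivalent phenol oxygens attacks the alkene carbon that carries ring C from the face opposite to palladium; this forms O1–C2, closes the furan ring in a 5-endo-trig mode (ring atoms O1, C7a, C3a, C3, C2) and leaves palladium on C3. Anti addition across the E alkene places the C2 hydrogen syn to palladium, so β-hydride elimination gives the C2=C3 bond and the aromatic furan, and dioxygen in DMSO returns zerovalent palladium to the divalent state. No stereocentre is formed, because C2 and C3 both end up trigonal. The choice between the two phenols does not arise, since rotation about the aryl–vinyl bond makes them identical, and the hydroxyl that is not used becomes the C4–OH. The selectivity that is needed is reaction at the conjugated, phenol-flanked stilbene alkene in preference to the trisubstituted prenyl alkenes; it is secured by the intramolecular nucleophile, by the weak binding of trisubstituted alkenes to divalent palladium, and by the silyl ether on ring C, which removes the only other phenol that could add to a neighbouring prenyl group. Sodium acetate takes up the acid released, so the prenyl ether and the electron-rich product are not exposed to HCl.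

Step 16
Reactants: 19 2-{2,2-dimethyl-6-(3-methylbut-2-en-1-yl)-7-[(triisopropylsilyl)oxy]-3,4-dihydro-2H-chromen-5-yl}-6-[(3-methylbut-2-en-1-yl)oxy]-1-benzofuran-4-ol
Product: 20 {[2-{2,2-dimethyl-6-(3-methylbut-2-en-1-yl)-7-[(triisopropylsilyl)oxy]-3,4-dihydro-2H-chromen-5-yl}-6-[(3-methylbut-2-en-1-yl)oxy]-1-benzofuran-4-yl]oxy}triisopropylsilane
Conditions: TIPSCl, imidazole, DMF, rt
Reagents that add atoms: chlorotriisopropylsilane, CC(C)[Si](Cl)(C(C)C)C(C)C
Why: Silylation of the only free hydroxyl; the bulky group shields C5 so that the following sigmatropic shift is directed to C7.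

Step 17
Reactants: 20 {[2-{2,2-dimethyl-6-(3-methylbut-2-en-1-yl)-7-[(triisopropylsilyl)oxy]-3,4-dihydro-2H-chromen-5-yl}-6-[(3-methylbut-2-en-1-yl)oxy]-1-benzofuran-4-yl]oxy}triisopropylsilane
Product: 21 2-{2,2-dimethyl-6-(3-methylbut-2-en-1-yl)-7-[(triisopropylsilyl)oxy]-3,4-dihydro-2H-chromen-5-yl}-7-(2-methylbut-3-en-2-yl)-4-[(triisopropylsilyl)oxy]-1-benzofuran-6-ol
Conditions: Eu(fod)3 (10 mol%), CHCl3, 70 °C (sealed tube)
Reagents that add atoms: none
Why: Lewis-acid-catalysed aromatic Claisen rearrangement of an aryl prenyl ether: the [3,3] shift bonds C7 to the tertiary allylic carbon and so creates the 1,1-dimethylallyl group, and enolisation restores the phenol. C7 should be preferred over C5 because C5 is flanked by the triisopropylsilyloxy group and because the C6–C7 bond of a 6-oxygenated benzofuran has the higher double-bond character; the para position C3a is a ring-fusion carbon, so no onward Cope shift can follow.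

Step 18
Reactants: 21 2-{2,2-dimethyl-6-(3-methylbut-2-en-1-yl)-7-[(triisopropylsilyl)oxy]-3,4-dihydro-2H-chromen-5-yl}-7-(2-methylbut-3-en-2-yl)-4-[(triisopropylsilyl)oxy]-1-benzofuran-6-ol
Product: 22 artopetelin C, 2-[7-hydroxy-2,2-dimethyl-6-(3-methylbut-2-en-1-yl)-3,4-dihydro-2H-chromen-5-yl]-7-(2-methylbut-3-en-2-yl)-1-benzofuran-4,6-diol
Conditions: Bu4NF, AcOH, THF, 0 °C
Reagents that add atoms: none
Why: Fluoride cleaves both aryl triisopropylsilyl ethers; acetic acid buffers the phenoxides so that the electron-rich triol is not exposed to strong base, and the three alkenes are untouched.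

## Compound list

1 | methyl 3,5-dihydroxybenzoate | COC(=O)c1cc(O)cc(O)c1 | starting material
2 | 3-chloro-3-methylbut-1-yne | C#CC(C)(C)Cl | starting material
3 | methyl 3-hydroxy-5-[(2-methylbut-3-yn-2-yl)oxy]benzoate | COC(=O)c1cc(O)cc(OC(C)(C)C#C)c1 | intermediate
4 | methyl 7-hydroxy-2,2-dimethyl-2H-chromene-5-carboxylate | COC(=O)c1cc(O)cc2OC(C)(C)C=Cc12 | intermediate
5 | methyl 7-hydroxy-2,2-dimethyl-3,4-dihydro-2H-chromene-5-carboxylate | COC(=O)c1cc(O)cc2OC(C)(C)CCc12 | intermediate
6 | methyl 2,2-dimethyl-7-[(2-methylbut-3-yn-2-yl)oxy]-3,4-dihydro-2H-chromene-5-carboxylate | COC(=O)c1cc(OC(C)(C)C#C)cc2OC(C)(C)CCc12 | intermediate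
7 | methyl 2,2-dimethyl-7-[(2-methylbut-3-en-2-yl)oxy]-3,4-dihydro-2H-chromene-5-carboxylate | COC(=O)c1cc(OC(C)(C)C=C)cc2OC(C)(C)CCc12 | intermediate
8 | methyl 7-hydroxy-2,2-dimethyl-6-(3-methylbut-2-en-1-yl)-3,4-dihydro-2H-chromene-5-carboxylate | COC(=O)c1c(CC=C(C)C)c(O)cc2OC(C)(C)CCc12 | intermediate
9 | methyl 2,2-dimethyl-6-(3-methylbut-2-en-1-yl)-7-[(triisopropylsilyl)oxy]-3,4-dihydro-2H-chromene-5-carboxylate | COC(=O)c1c(CC=C(C)C)c(O[Si](C(C)C)(C(C)C)C(C)C)cc2OC(C)(C)CCc12 | intermediate
10 | {2,2-dimethyl-6-(3-methylbut-2-en-1-yl)-7-[(triisopropylsilyl)oxy]-3,4-dihydro-2H-chromen-5-yl}methanol | OCc1c(CC=C(C)C)c(O[Si](C(C)C)(C(C)C)C(C)C)cc2OC(C)(C)CCc12 | intermediate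
11 | {[5-(bromomethyl)-2,2-dimethyl-6-(3-methylbut-2-en-1-yl)-3,4-dihydro-2H-chromen-7-yl]oxy}triisopropylsilane | BrCc1c(CC=C(C)C)c(O[Si](C(C)C)(C(C)C)C(C)C)cc2OC(C)(C)CCc12 | intermediate
12 | diethyl ({2,2-dimethyl-6-(3-methylbut-2-en-1-yl)-7-[(triisopropylsilyl)oxy]-3,4-dihydro-2H-chromen-5-yl}methyl)phosphonate | CCOP(=O)(OCC)Cc1c(CC=C(C)C)c(O[Si](C(C)C)(C(C)C)C(C)C)cc2OC(C)(C)CCc12 | intermediate
13 | 2,4,6-trihydroxybenzaldehyde | O=Cc1c(O)cc(O)cc1O | starting material
14 | prenyl bromide (1-bromo-3-methylbut-2-ene) | CC(C)=CCBr | starting material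
15 | 2,6-dihydroxy-4-[(3-methylbut-2-en-1-yl)oxy]benzaldehyde | CC(C)=CCOc1cc(O)c(C=O)c(O)c1 | intermediate
16 | 2,6-bis[(tert-butyldimethylsilyl)oxy]-4-[(3-methylbut-2-en-1-yl)oxy]benzaldehyde | CC(C)=CCOc1cc(O[Si](C)(C)C(C)(C)C)c(C=O)c(O[Si](C)(C)C(C)(C)C)c1 | intermediate
17 | (E)-1-{2,6-bis[(tert-butyldimethylsilyl)oxy]-4-[(3-methylbut-2-en-1-yl)oxy]phenyl}-2-{2,2-dimethyl-6-(3-methylbut-2-en-1-yl)-7-[(triisopropylsilyl)oxy]-3,4-dihydro-2H-chromen-5-yl}ethene | CC(C)=CCOc1cc(O[Si](C)(C)C(C)(C)C)c(/C=C/c2c(CC=C(C)C)c(O[Si](C(C)C)(C(C)C)C(C)C)cc3OC(C)(C)CCc23)c(O[Si](C)(C)C(C)(C)C)c1 | intermediate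
18 | (E)-2-(2-{2,2-dimethyl-6-(3-methylbut-2-en-1-yl)-7-[(triisopropylsilyl)oxy]-3,4-dihydro-2H-chromen-5-yl}ethenyl)-5-[(3-methylbut-2-en-1-yl)oxy]benzene-1,3-diol | CC(C)=CCOc1cc(O)c(/C=C/c2c(CC=C(C)C)c(O[Si](C(C)C)(C(C)C)C(C)C)cc3OC(C)(C)CCc23)c(O)c1 | intermediate
19 | 2-{2,2-dimethyl-6-(3-methylbut-2-en-1-yl)-7-[(triisopropylsilyl)oxy]-3,4-dihydro-2H-chromen-5-yl}-6-[(3-methylbut-2-en-1-yl)oxy]-1-benzofuran-4-ol | CC(C)=CCOc1cc(O)c2cc(-c3c(CC=C(C)C)c(O[Si](C(C)C)(C(C)C)C(C)C)cc4OC(C)(C)CCc34)oc2c1 | intermediate
20 | {[2-{2,2-dimethyl-6-(3-methylbut-2-en-1-yl)-7-[(triisopropylsilyl)oxy]-3,4-dihydro-2H-chromen-5-yl}-6-[(3-methylbut-2-en-1-yl)oxy]-1-benzofuran-4-yl]oxy}triisopropylsilane | CC(C)=CCOc1cc(O[Si](C(C)C)(C(C)C)C(C)C)c2cc(-c3c(CC=C(C)C)c(O[Si](C(C)C)(C(C)C)C(C)C)cc4OC(C)(C)CCc34)oc2c1 | intermediate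
21 | 2-{2,2-dimethyl-6-(3-methylbut-2-en-1-yl)-7-[(triisopropylsilyl)oxy]-3,4-dihydro-2H-chromen-5-yl}-7-(2-methylbut-3-en-2-yl)-4-[(triisopropylsilyl)oxy]-1-benzofuran-6-ol | C=CC(C)(C)c1c(O)cc(O[Si](C(C)C)(C(C)C)C(C)C)c2cc(-c3c(CC=C(C)C)c(O[Si](C(C)C)(C(C)C)C(C)C)cc4OC(C)(C)CCc34)oc12 | intermediate
22 | artopetelin C, 2-[7-hydroxy-2,2-dimethyl-6-(3-methylbut-2-en-1-yl)-3,4-dihydro-2H-chromen-5-yl]-7-(2-methylbut-3-en-2-yl)-1-benzofuran-4,6-diol | C=CC(C)(C)c1c(O)cc(O)c2cc(-c3c(CC=C(C)C)c(O)cc4c3CCC(C)(C)O4)oc12 | target

## Step count and least certain steps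

Total step count: 18. Longest linear sequence: 16 steps (steps 1–10, then 13–18); the ring A branch (steps 11–12) joins at step 13.

Step 15 (key step). The likely failure is over-oxidation of the electron-rich phloroglucinol ring, or ionisation of the aryl prenyl ether by zerovalent palladium before it is reoxidised, with loss of the prenyl group; slow turnover under dioxygen would make both worse. Fallback: from 18, one of the two equivalent hydroxyls is silylated first (TIPSCl, one equivalent, imidazole, CH2Cl2, 0 °C) to the mono(triisopropylsilyl) ether of the stilbene F1. F1 is then cyclised without a metal by PhI(OAc)2 in MeCN at 0 °C → rt, the known hypervalent-iodine oxidative cyclisation of 2-hydroxystilbenes. Blocking the second phenol removes the quinone-forming pathway, and the product is 20, so the route is rejoined at 20 and step 16 is not needed.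

Step 6. The likely failure is incomplete regiocontrol of the [3,3] shift, with part of the prenyl group delivered to C8 between the two oxygens, or loss of the allyl unit as a diene on heating. Step 2 rests on the same directing effects, but there the wrong isomer is removed at the start from cheap material. Fallback: from 5, bromination with NBS in MeCN at −20 °C, expected at C6 (para to the ring oxygen, as 3,5-dialkoxybenzoates brominate next to the ester), gives methyl 6-bromo-7-hydroxy-2,2-dimethyl-3,4-dihydro-2H-chromene-5-carboxylate F2. Silylation (TIPSCl, imidazole, DMF) gives methyl 6-bromo-2,2-dimethyl-7-[(triisopropylsilyl)oxy]-3,4-dihydro-2H-chromene-5-carboxylate F3, and Stille coupling of F3 with tributyl(3-methylbut-2-en-1-yl)stannane (Pd2(dba)3, P(t-Bu)3, CsF, dioxane, 90 °C) gives 9, where the route is rejoined.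

Step 13. The likely failures are slow addition, because the aldehyde is di-ortho-substituted and electron-rich and the phosphonate anion is flanked by two alkyl groups, and migration of a silyl group from a ring A oxygen to the intermediate alkoxide, which would stop the elimination. Fallback: from 11, magnesium insertion (Mg, Et2O, 0 °C, slow addition) gives the benzylic Grignard reagent bromo({2,2-dimethyl-6-(3-methylbut-2-en-1-yl)-7-[(triisopropylsilyl)oxy]-3,4-dihydro-2H-chromen-5-yl}methyl)magnesium F4, used in situ. Addition of F4 to 16 in THF at −78 °C with a cold quench gives the racemic carbinol 1-{2,6-bis[(tert-butyldimethylsilyl)oxy]-4-[(3-methylbut-2-en-1-yl)oxy]phenyl}-2-{2,2-dimethyl-6-(3-methylbut-2-en-1-yl)-7-[(triisopropylsilyl)oxy]-3,4-dihydro-2H-chromen-5-yl}ethan-1-ol F5. Dehydration of F5 with catalytic pyridinium p-toluenesulfonate in toluene at 60 °C, easy because the carbinol carbon is benzylic to the trioxygenated ring, gives the E-stilbene 17.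

Step 14. The likely failure is insufficient discrimination between the silyl ethers: partial loss of the ring C triisopropylsilyl ether, or incomplete cleavage on ring A. Fallback: from 15, both phenols are protected as methoxymethyl ethers (MOMCl, NaH, DMF, 0 °C) to 2,6-bis(methoxymethoxy)-4-[(3-methylbut-2-en-1-yl)oxy]benzaldehyde F6. Olefination of F6 with 12 as in step 13 gives the bis(methoxymethyl) ether of the stilbene F7. The acetals of F7 are exchanged with TMSOTf and 2,2'-bipyridyl in MeCN at 0 °C for trimethylsilyl groups, giving the bis(trimethylsilyl) ether F8 (not isolated), which water hydrolyses to 18. The acetal and the triisopropylsilyl ether then differ in kind, not only in rate.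

Step 17. The likely failures are partial migration to C5, loss of the prenyl group, a 1,3-shift under Lewis acid that gives the unbranched isomer, and acid-promoted addition of the new C6 phenol to the neighbouring vinyl group. Fallback: from 20, the rearrangement is run thermally with trapping (Ac2O, PhNEt2, 185 °C), so that the phenol is acetylated as it forms and cannot react further; this gives 2-{2,2-dimethyl-6-(3-methylbut-2-en-1-yl)-7-[(triisopropylsilyl)oxy]-3,4-dihydro-2H-chromen-5-yl}-7-(2-methylbut-3-en-2-yl)-4-[(triisopropylsilyl)oxy]-1-benzofuran-6-yl acetate F9. Methanolysis of F9 (K2CO3, MeOH, 0 °C) returns 21.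

## Further compounds

F1 | step 15 | (E)-2-(2-{2,2-dimethyl-6-(3-methylbut-2-en-1-yl)-7-[(triisopropylsilyl)oxy]-3,4-dihydro-2H-chromen-5-yl}ethenyl)-5-[(3-methylbut-2-en-1-yl)oxy]-3-[(triisopropylsilyl)oxy]phenol | CC(C)=CCOc1cc(O)c(/C=C/c2c(CC=C(C)C)c(O[Si](C(C)C)(C(C)C)C(C)C)cc3OC(C)(C)CCc23)c(O[Si](C(C)C)(C(C)C)C(C)C)c1
F2 | step 6 | methyl 6-bromo-7-hydroxy-2,2-dimethyl-3,4-dihydro-2H-chromene-5-carboxylate | COC(=O)c1c(Br)c(O)cc2OC(C)(C)CCc12
F3 | step 6 | methyl 6-bromo-2,2-dimethyl-7-[(triisopropylsilyl)oxy]-3,4-dihydro-2H-chromene-5-carboxylate | COC(=O)c1c(Br)c(O[Si](C(C)C)(C(C)C)C(C)C)cc2OC(C)(C)CCc12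
F4 | step 13 | bromo({2,2-dimethyl-6-(3-methylbut-2-en-1-yl)-7-[(triisopropylsilyl)oxy]-3,4-dihydro-2H-chromen-5-yl}methyl)magnesium | Br[Mg]Cc1c(CC=C(C)C)c(O[Si](C(C)C)(C(C)C)C(C)C)cc2OC(C)(C)CCc12
F5 | step 13 | racemic 1-{2,6-bis[(tert-butyldimethylsilyl)oxy]-4-[(3-methylbut-2-en-1-yl)oxy]phenyl}-2-{2,2-dimethyl-6-(3-methylbut-2-en-1-yl)-7-[(triisopropylsilyl)oxy]-3,4-dihydro-2H-chromen-5-yl}ethan-1-ol | CC(C)=CCOc1cc(O[Si](C)(C)C(C)(C)C)c(C(O)Cc2c(CC=C(C)C)c(O[Si](C(C)C)(C(C)C)C(C)C)cc3OC(C)(C)CCc23)c(O[Si](C)(C)C(C)(C)C)c1
F6 | step 14 | 2,6-bis(methoxymethoxy)-4-[(3-methylbut-2-en-1-yl)oxy]benzaldehyde | COCOc1cc(OCC=C(C)C)cc(OCOC)c1C=O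
F7 | step 14 | (E)-1-{2,6-bis(methoxymethoxy)-4-[(3-methylbut-2-en-1-yl)oxy]phenyl}-2-{2,2-dimethyl-6-(3-methylbut-2-en-1-yl)-7-[(triisopropylsilyl)oxy]-3,4-dihydro-2H-chromen-5-yl}ethene | COCOc1cc(OCC=C(C)C)cc(OCOC)c1/C=C/c1c(CC=C(C)C)c(O[Si](C(C)C)(C(C)C)C(C)C)cc2OC(C)(C)CCc12
F8 | step 14 | (E)-1-{4-[(3-methylbut-2-en-1-yl)oxy]-2,6-bis[(trimethylsilyl)oxy]phenyl}-2-{2,2-dimethyl-6-(3-methylbut-2-en-1-yl)-7-[(triisopropylsilyl)oxy]-3,4-dihydro-2H-chromen-5-yl}ethene | C[Si](C)(C)Oc1cc(OCC=C(C)C)cc(O[Si](C)(C)C)c1/C=C/c1c(CC=C(C)C)c(O[Si](C(C)C)(C(C)C)C(C)C)cc2OC(C)(C)CCc12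
F9 | step 17 | 2-{2,2-dimethyl-6-(3-methylbut-2-en-1-yl)-7-[(triisopropylsilyl)oxy]-3,4-dihydro-2H-chromen-5-yl}-7-(2-methylbut-3-en-2-yl)-4-[(triisopropylsilyl)oxy]-1-benzofuran-6-yl acetate | C=CC(C)(C)c1c(OC(C)=O)cc(O[Si](C(C)C)(C(C)C)C(C)C)c2cc(-c3c(CC=C(C)C)c(O[Si](C(C)C)(C(C)C)C(C)C)cc4OC(C)(C)CCc34)oc12
A1 | alternative 1 | 1-{2-[4,6-bis(tert-butyldimethylsilyloxy)-7-(2-methylbut-3-en-2-yl)-1-benzofuran-2-yl]-4,6-dihydroxy-3-(3-methylbut-2-en-1-yl)phenyl}-3-methylbut-2-en-1-one | C=CC(C)(C)c1c(O[Si](C)(C)C(C)(C)C)cc(O[Si](C)(C)C(C)(C)C)c2cc(-c3c(CC=C(C)C)c(O)cc(O)c3C(=O)C=C(C)C)oc12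
A2 | alternative 1 | 1-[4,6-bis(tert-butyldimethylsilyloxy)-7-(2-methylbut-3-en-2-yl)-1-benzofuran-2-yl]-5-methylhex-4-en-1-yn-3-one | C=CC(C)(C)c1c(O[Si](C)(C)C(C)(C)C)cc(O[Si](C)(C)C(C)(C)C)c2cc(C#CC(=O)C=C(C)C)oc12
A3 | alternative 1 | 1-methoxy-7-methyl-1,3-bis(trimethylsilyloxy)octa-1,3,6-triene | COC(O[Si](C)(C)C)=CC(O[Si](C)(C)C)=CCC=C(C)C
A4 | alternative 2 | artopetelin C tris(silyl ether), C4 and C6 tert-butyldimethylsilyl, C3' triisopropylsilyl | C=CC(C)(C)c1c(O[Si](C)(C)C(C)(C)C)cc(O[Si](C)(C)C(C)(C)C)c2cc(-c3c(CC=C(C)C)c(O[Si](C(C)C)(C(C)C)C(C)C)cc4c3CCC(C)(C)O4)oc12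
A5 | alternative 2 | 4,6-bis(tert-butyldimethylsilyloxy)-7-(2-methylbut-3-en-2-yl)-1-benzofuran | C=CC(C)(C)c1c(O[Si](C)(C)C(C)(C)C)cc(O[Si](C)(C)C(C)(C)C)c2ccoc12
A6 | alternative 2 | 6-iodo-2,2-dimethyl-7-[(triisopropylsilyl)oxy]-3,4-dihydro-2H-chromen-5-yl 4-chlorobenzenesulfonate | CC(C)[Si](Oc1cc2OC(C)(C)CCc2c(OS(=O)(=O)c2ccc(Cl)cc2)c1I)(C(C)C)C(C)C
A7 | alternative 3 | 2-{7-[(tert-butyldimethylsilyl)oxy]-2,2-dimethyl-6-(3-methylbut-2-en-1-yl)-3,4-dihydro-2H-chromen-5-yl}-7-(2-methylbut-3-en-2-yl)-6-[(triisopropylsilyl)oxy]-1-benzofuran-4-ol | C=CC(C)(C)c1c(O[Si](C(C)C)(C(C)C)C(C)C)cc(O)c2cc(-c3c(CC=C(C)C)c(O[Si](C)(C)C(C)(C)C)cc4c3CCC(C)(C)O4)oc12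
A8 | alternative 3 | 2-diazo-1-(5-{7-[(tert-butyldimethylsilyl)oxy]-2,2-dimethyl-6-(3-methylbut-2-en-1-yl)-3,4-dihydro-2H-chromen-5-yl}furan-2-yl)-3,3-dimethylpent-4-en-1-one | [N-]=[N+]=C(C(=O)c1ccc(-c2c(CC=C(C)C)c(O[Si](C)(C)C(C)(C)C)cc3OC(C)(C)CCc23)o1)C(C)(C)C=C
A9 | alternative 3 | (ethynyloxy)triisopropylsilane | C#CO[Si](C(C)C)(C(C)C)C(C)C
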